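(The numbers in the tables stem from a simulated flask for an exercise; the scatter is artificial.)

Count the turnovers of a flask before reading its percentages. Starting material and partner make target, and we are asked what share of target plus side product is target, flask by flask.

| flask | starting material | partner | remark | time |
|---|---|---|---|---|
| Friday's | 5 mM | 2.5 mM | run made earlier |  |
| Tuesday's | 2.5 mM | 2.5 mM | run made earlier |  |
| Monday's | 3.8 mM | 2.5 mM | run made earlier |  |
| Saturday's | 5 mM | 1.2 mM | run made earlier |  |
| cedar | 5.0 mM (in portions, 5, over 5.0 min) | 2.50 mM | first portion at the start, last at 5.0 min | 6.0 min |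
| elm | 5.0 mM (fed, over 5.0 min) | 2.50 mM | all else is in the flask from the start; the feed brings no volume worth counting | 6.0 min |
| maple | 5.0 mM | 2.50 mM | everything together at the start | 6.0 min |
| birch | 5.0 mM | 2.50 mM (fed, over 5.0 min) | all else is in the flask from the start; the feed brings no volume worth counting | 6.0 min |

| run | time / min | target / % | side product / % | starting material / % |
|---|---|---|---|---|
| Friday's | 0.833 | 42.0 | 14.5 | 21.2 |
| Friday's | 2.00 | 36.0 | 23.4 | 10.7 |
| Friday's | 2.50 | 36.1 | 25.4 | 7.1 |
| Friday's | 4.00 | 33.4 | 29.5 | 6.7 |
| Tuesday's | 1.33 | 99.2 | 0 | 0 |
| Tuesday's | 2.50 | 98.5 | 0 | 0.4 |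
| Tuesday's | 4.00 | 100.1 | 0.8 | 0.3 |
| Tuesday's | 5.00 | 98.5 | 0.2 | 0.1 |
| Monday's | 0.667 | 60.0 | 7.9 | 20.3 |
| Monday's | 1.50 | 57.7 | 18.2 | 14.6 |
| Monday's | 3.00 | 54.4 | 24.5 | 6.0 |
| Monday's | 5.00 | 50.0 | 27.7 | 4.8 |
| Saturday's | 0.417 | 21.6 | 6.5 | 42.5 |
| Saturday's | 0.833 | 18.9 | 7.7 | 31.7 |
| Saturday's | 2.00 | 18.0 | 13.6 | 16.3 |
| Saturday's | 5.00 | 12.5 | 19.6 | 7.9 |

(readings scatter by 1 percentage point)

- in percentages every species weighs as the starting material in it: one side product counts as two
- the numbers in the tables scatter with a standard deviation of 1 percentage point

1. the flask with the highest share of target in target plus side product ("all alike" if they lie within 1.5 percentage points) (cedar / elm / maple / birch / all alike)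
2. share of target in target plus side product at the end, cedar
3. share of target in target plus side product at the end, elm
4. share of target in target plus side product at the end, maple
5. share of target in target plus side product at the end, birch

Take the main step first: one starting material and one partner give one target. In Tuesday's run, with equal charges, the last reading gives a share of 99.8%. On Friday partner is the limiting reagent, so target can reach 50.0% of the charge.

Now add a second turn: one more starting material carries a target into side product, which holds two and counts double. At Friday's last reading, at 4.00 min, target plus half the side product is 48.2%, close to that ceiling, so this sum is the target ever made. Of it, 0.306 has gone on; we call this part f, the second-turn fraction. Target is then 1 − f and side product 2f, so the share is (1 − f)/(1 + f), here 53.1%.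

Last comes what the columns do not show. Friday's readings leave 30.4% of the charge unaccounted for, twice what the second turn took. This loss leaves the target ever made alone and competes for starting material. The 6.7% still present can raise f by its amount divided by the target ever made, to 0.445, a share of 38.4%. Maple has Friday's charges, so we place it between these two shares: 53.1% if it stands as Friday's run did at 4.00 min, and the lower one if the 6.7% still present then goes wholly into the second turn.

The forecast gives 58% for cedar, 54% for elm, 50% for maple and 83% for birch, and names birch; for birch, where A is starting material and P target, it says “A is lost before much P exists”.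

The flasks give 58.5% for cedar, 56.5% for elm, 51.0% for maple and 83.0% for birch, so birch stands highest. The unseen loss is the homo dimer.

    starting material + partner → target, rate k1*[starting material]^0.5*[partner]^0.5 (k = 1.40 s⁻¹)
    2 starting material → homo dimer (k = 3.60 L mol⁻¹ s⁻¹)
    starting material + target → side product (k = 1.90 L mol⁻¹ s⁻¹)

Has each flask come to rest? Maple at 6.0 min holds 33.8% target and 32.4% side product, so f is 0.324, with 3.02% starting material left. If that remainder takes the second turn, f gains 0.0604 and the share falls to 44.5%; at ten times the time maple reads 45.3%. Birch holds 0% starting material, so its f stays 0.0927, and at 60.0 min its share reads 83.0%.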